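## Analysis of the target

- Target 15 is a β-resorcylic acid. One benzene ring (ring A) carries the carboxyl group at C1, free hydroxyls at C2 and C4, and at C6 an unbranched thirteen-carbon chain (C1'–C13') ending in a primary alcohol. There is no second ring.
- The only stereocentre is C2', an (R)-configured secondary carbinol present as its acetate. Only absolute configuration has to be controlled.
- C2' lies between two methylene groups, the benzylic C1' and C3' of the long chain. They differ little in size close to the stereocentre, so ketone reduction or kinetic resolution would discriminate poorly.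
- Four hydroxylic functions (carboxylic acid, two phenols, primary alcohol) must end up free while the one secondary oxygen stays acetylated. This excludes a hydrolytic final deprotection and a selective acetylation of a polyol.
- A free C2' hydroxyl would sit within reach of the C1 carboxyl carbon and would close a six-membered lactone. The 2-hydroxybenzoic acid unit also decarboxylates under acid or heat.
- The C2' oxygen should therefore be acylated from the moment it becomes a carbinol oxygen, and the last step should be neutral and run at room temperature.
- The strategy rests on C2' being a dialkylcarbinol ester. C1'–C2' can come from an arylacetaldehyde, the acetyl group from an acyl bromide and C3'–C13' from a terminal olefin, so the C2'–C3' bond, the acetate and the configuration are made together.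

## Retrosynthetic reasoning

**15 to 14.** Target 15 is traced back to its tetrabenzyl derivative 14 by cutting the four O–CH2Ph bonds at the C1 carboxyl, the C2 and C4 phenols and the C13' alcohol. One protecting group is used for all four because hydrogenolysis is neutral and spares the acetate, whose C2'–O bond is homobenzylic and not benzylic. The gain is a one-step endgame without acid or base. The forward reaction only has to cleave four benzylic C–O bonds.

**14 to 9, 12 and 11.** In 14 the bonds C2'–C3' and O–C(acetyl) are cut. This is the one place in the chain where a cut gives three simple achiral pieces and removes the stereocentre: C1'–C2' falls back to aldehyde 9, the acetyl group to acetyl bromide 12, and C3'–C13' to terminal olefin 11. A cut at C1'–C2' or C6–C1' would need an enantiopure chain fragment made separately and would pass through a C2' oxygen that is free or must later be re-protected. Forward, 9 and 12 must combine to the racemic 1-bromoalkyl acetate 13. A chiral nickel catalyst and a hydride source must then join 13 to the terminal carbon of 11 and fix the C2' configuration whichever enantiomer of 13 reacts.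

**9 to 7.** Aldehyde 9 is too labile to carry over several steps, so it is taken back to diester 7 by changing the oxidation level at C2' only. No C–C bond is cut. The gain is a stable precursor whose two ester groups differ strongly in steric and electronic demand. The forward reaction must reduce the unhindered aliphatic methyl ester to the aldehyde, through hemiacetal 8, and leave the di-ortho-substituted benzyl benzoate alone.

**7 to 3.** In 7 the ester O–CH2Ph bond is cut to give acid 6 and benzyl bromide 2. Acid 6 is taken back to aldehyde 5, and in 5 the bond between ring carbon C1 and the formyl carbon is cut to give 3. The cut is made there because C1 is para to one ether oxygen, ortho to the other and next to the side chain, which is the site that electrophilic substitution prefers. The carboxyl carbon therefore enters by Vilsmeier formylation (through iminium salt 4) and is raised by Pinnick oxidation. The gain is that the substituted ring is bought and not constructed.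

**3 to 1, and 11 to 10.** The aryl ether bonds of 3 are cut to the commercial diphenol 1 and benzyl bromide 2, and the ether bond of 11 to undec-10-en-1-ol 10 and 2. Both forward reactions are Williamson etherifications.

## Alternatives that were turned down

**Alternative 1:** biomimetic aromatisation.
- Disconnection: ring bond C1–C6, so that ring A is assembled from an open polyketide-type chain.
- Forward key step: thermolysis of the diketo-dioxinone A2 with in-situ alcoholysis opens the dioxinone to the open-chain triketo benzyl ester A3. Aldol closure between C1 and the C6 carbonyl and dehydration give the resorcylate A1.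
- For it: the substitution pattern of ring A is fixed by the chain and no electrophilic substitution is needed. No arylacetaldehyde is handled. On these two points it is stronger than the chosen route.
- Against it: A1 carries a silyl ether at C2' and two free phenols. Reaching the target needs phenol protection, desilylation (which exposes the C2' hydroxyl next to the ortho benzyl ester and invites lactonisation), acetylation and hydrogenolysis. In A2 and A3 the silyloxy group is β to a ketone and can be lost by elimination. A2 itself needs a separately made enantiopure β-silyloxy acyl unit and two C-acylations.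
- Comparison: the chosen strategy offers roughly half the step count and an acetate that is installed together with the stereocentre.

**Alternative 2:** aryne three-component coupling.
- Disconnection: the two ring–substituent bonds C6–C1' and C1–CO2H.
- Forward key step: ortho-lithiation of fluoroarene A5 and loss of fluoride give aryne A6. The allylic Grignard reagent A7 adds at the aryne carbon remote from the neighbouring benzyloxy group, and carboxylation of the new aryl–magnesium bond gives acid A4.
- For it: it is the most convergent way to the 1,2,3,5-substituted ring and needs no formylation or oxidation. On convergence at the arene it is stronger than the chosen route.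
- Against it: A4 has neither the C2' oxygen nor the stereocentre. The methylidene group would have to be cleaved to a carbonyl group, which is prone to cyclise onto the neighbouring carboxyl. That carbonyl would then be reduced enantioselectively although it is flanked by two methylenes. The resulting free hydroxyl could lactonise before it is acetylated. A7 also has to be prepared.
- Comparison: the chosen strategy couples stereocontrol to the bond formation and never exposes a C2' hydroxyl.

**Alternative 3:** benzannulation.
- Disconnection: ring bonds C1–C2 and C5–C6.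
- Forward key step: [4+2] cycloaddition of the dioxinone-derived silyloxy diene A9 with the chiral ynoate A10, then loss of the ketal and silyl fragments, gives resorcylate A8.
- For it: the acetate and the configuration are already in A10, so the configuration does not depend on catalyst performance, and A8 needs only one hydrogenolysis. On stereochemical certainty and on the short endgame it is as strong as or stronger than the chosen route.
- Against it: a 3-alkyl ynoate is a reluctant dienophile, and the forcing conditions it needs threaten the sensitive ketene acetal A9. The homopropargylic acetate of A10 can isomerise or eliminate. A10 must be built in several steps from an enantiopure building block.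
- Comparison: the chosen strategy makes the stereocentre from achiral commercial materials in one catalytic step and reaches the target in fewer operations.

Key step: step 7

Remark on the chemistry: the sense of induction of the bis(oxazoline)–nickel catalyst for the electrophile derived from 9 cannot be assigned from first principles. It is assumed that one antipode of ligand L*, 2,2'-(propane-2,2-diyl)bis(4-isopropyl-4,5-dihydrooxazole), delivers the (2R)-acetate; that antipode is to be chosen by a calibration run, both being available.

## Route

**Step 1**
Reactants: 1 methyl 2-(3,5-dihydroxyphenyl)acetate; 2 benzyl bromide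
Product: 3 methyl 2-[3,5-bis(benzyloxy)phenyl]acetate
Conditions: 2 (2.3 equiv), K2CO3, DMF, rt
Reagents that add atoms: none
Why: Williamson ether synthesis; K2CO3 deprotonates the phenols but not the arylacetate methylene, so O-benzylation should be clean.

**Step 2**
Reactants: 3 methyl 2-[3,5-bis(benzyloxy)phenyl]acetate
Product: 5 methyl 2-[3,5-bis(benzyloxy)-2-formylphenyl]acetate, via aryl iminium chloride 4 (not isolated)
Conditions: POCl3, DMF, 0 °C to 60 °C; then aq. NaOAc, rt
Reagents that add atoms: N,N-dimethylformamide CN(C)C=O; water O
Why: Vilsmeier–Haack formylation; the chloroiminium electrophile should attack para to one benzyloxy group and ortho to the other, next to the side chain, rather than the more congested site between the two ether groups, as is usual for 5-alkylresorcinol diethers. Hydrolysis of 4 gives the aldehyde.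

**Step 3**
Reactants: 5 methyl 2-[3,5-bis(benzyloxy)-2-formylphenyl]acetate
Product: 6 2,4-bis(benzyloxy)-6-(2-methoxy-2-oxoethyl)benzoic acid
Conditions: NaClO2, NaH2PO4, 2-methyl-2-butene, t-BuOH/THF/H2O, 0 °C to rt
Reagents that add atoms: sodium chlorite [Na+].[O-]Cl=O
Why: Pinnick oxidation; chlorous acid oxidises the aldehyde and the alkene scavenges hypochlorous acid, which protects the electron-rich ring from chlorination. The ester and ethers are inert.

**Step 4**
Reactants: 6 2,4-bis(benzyloxy)-6-(2-methoxy-2-oxoethyl)benzoic acid; 2 benzyl bromide
Product: 7 benzyl 2,4-bis(benzyloxy)-6-(2-methoxy-2-oxoethyl)benzoate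
Conditions: 2 (1.2 equiv), K2CO3, DMF, rt
Reagents that add atoms: none
Why: carboxylate O-alkylation (SN2 at the benzylic carbon); it takes place at oxygen, so the steric shielding of the di-ortho-substituted carboxyl carbon does not matter.

**Step 5**
Reactants: 7 benzyl 2,4-bis(benzyloxy)-6-(2-methoxy-2-oxoethyl)benzoate
Product: 9 benzyl 2,4-bis(benzyloxy)-6-(2-oxoethyl)benzoate, via aluminium hemiacetal 8 (not isolated)
Conditions: i-Bu2AlH (1.05 equiv), CH2Cl2, −78 °C; MeOH, then aq. KNaC4H4O6, −78 °C to rt
Reagents that add atoms: none
Why: partial reduction of an ester with diisobutylaluminium hydride; the unhindered aliphatic methyl ester should react first, while the benzoate is flanked by two ortho substituents and deactivated by two donor oxygens. Hemiacetal 8 persists at −78 °C and releases the aldehyde only on work-up; 9 is used at once.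

**Step 6**
Reactants: 10 undec-10-en-1-ol; 2 benzyl bromide
Product: 11 11-(benzyloxy)undec-1-ene
Conditions: NaH, 2 (1.2 equiv), n-Bu4NI (cat.), THF/DMF, 0 °C to rt
Reagents that add atoms: none
Why: Williamson ether synthesis of a primary alkoxide; the terminal olefin is untouched.

**Step 7**
Reactants: 9 benzyl 2,4-bis(benzyloxy)-6-(2-oxoethyl)benzoate; 12 acetyl bromide; 11 11-(benzyloxy)undec-1-ene
Product: 14 benzyl 6-[(2R)-2-acetoxy-13-(benzyloxy)tridecyl]-2,4-bis(benzyloxy)benzoate, via racemic 1-bromoalkyl acetate 13 (not isolated)
Conditions: 12 (1.05 equiv), CH2Cl2, 0 °C, volatiles removed; then 11 (1.5 equiv), NiBr2·glyme (10 mol %), bis(oxazoline) L* (12 mol %), (EtO)3SiH (2 equiv), K3PO4·H2O (2 equiv), DMA/i-Pr2O, 0 °C to rt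
Reagents that add atoms: none
Why: The closest known reaction type is the nickel-catalysed enantioconvergent coupling of racemic 1-haloalkyl esters with olefins and a hydrosilane, run here in its one-pot four-component form with 9 as a new aliphatic aldehyde. Acetyl bromide 12 adds across the C=O of 9 to give racemic 13, so the C2' oxygen is acylated as it is formed and a free hydroxyl that could lactonise onto the ortho ester never exists. NiBr2·glyme, L* and the silane give L*Ni–H, which inserts the terminal olefin 11 with anti-Markovnikov regiochemistry to a primary alkylnickel; the unbiased monosubstituted olefin secures this. Bromine-atom abstraction from either enantiomer of 13 gives the same planar α-acetoxy radical, which erases the configuration of 13. The chiral alkylnickel captures the radical, and reductive elimination from trivalent nickel forms C2'–C3'; the ligand L* on nickel is the element that controls the new C2' stereocentre, (R) with the antipode fixed in the remark. No ring is closed. The step needs enantioselectivity (from L*), linear regioselectivity (from the terminal olefin) and chemoselectivity: the benzyl ethers and the hindered benzyl benzoate are inert to L*Ni–H, and 9 is consumed by 12 before the silane is added, so carbonyl hydrosilylation cannot compete.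

**Step 8**
Reactants: 14 benzyl 6-[(2R)-2-acetoxy-13-(benzyloxy)tridecyl]-2,4-bis(benzyloxy)benzoate
Product: 15 2-[(2R)-2-acetoxy-13-hydroxytridecyl]-4,6-dihydroxybenzoic acid
Conditions: H2 (1 atm), Pd/C (10 %), EtOAc, rt
Reagents that add atoms: none
Why: catalytic hydrogenolysis of two aryl benzyl ethers, one alkyl benzyl ether and one benzyl ester; the C2'–O bond is not benzylic, so the acetate and the stereocentre are untouched. Neutral conditions at room temperature avoid lactonisation and decarboxylation.

## Compound list

1 | methyl 2-(3,5-dihydroxyphenyl)acetate | COC(=O)Cc1cc(O)cc(O)c1 | starting material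
2 | benzyl bromide | BrCc1ccccc1 | starting material
3 | methyl 2-[3,5-bis(benzyloxy)phenyl]acetate | COC(=O)Cc1cc(OCc2ccccc2)cc(OCc2ccccc2)c1 | intermediate
4 | N-{[2,4-bis(benzyloxy)-6-(2-methoxy-2-oxoethyl)phenyl]methylidene}-N-methylmethanaminium chloride | COC(=O)Cc1cc(OCc2ccccc2)cc(OCc2ccccc2)c1C=[N+](C)C.[Cl-] | intermediate
5 | methyl 2-[3,5-bis(benzyloxy)-2-formylphenyl]acetate | COC(=O)Cc1cc(OCc2ccccc2)cc(OCc2ccccc2)c1C=O | intermediate
6 | 2,4-bis(benzyloxy)-6-(2-methoxy-2-oxoethyl)benzoic acid | COC(=O)Cc1cc(OCc2ccccc2)cc(OCc2ccccc2)c1C(=O)O | intermediate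
7 | benzyl 2,4-bis(benzyloxy)-6-(2-methoxy-2-oxoethyl)benzoate | COC(=O)Cc1cc(OCc2ccccc2)cc(OCc2ccccc2)c1C(=O)OCc1ccccc1 | intermediate
8 | benzyl 2,4-bis(benzyloxy)-6-{2-[(diisobutylalumanyl)oxy]-2-methoxyethyl}benzoate | COC(Cc1cc(OCc2ccccc2)cc(OCc2ccccc2)c1C(=O)OCc1ccccc1)O[Al](CC(C)C)CC(C)C | intermediate
9 | benzyl 2,4-bis(benzyloxy)-6-(2-oxoethyl)benzoate | O=CCc1cc(OCc2ccccc2)cc(OCc2ccccc2)c1C(=O)OCc1ccccc1 | intermediate
10 | undec-10-en-1-ol | C=CCCCCCCCCCO | starting material
11 | 11-(benzyloxy)undec-1-ene | C=CCCCCCCCCCOCc1ccccc1 | intermediate
12 | acetyl bromide | CC(=O)Br | starting material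
13 | racemic benzyl 6-(2-acetoxy-2-bromoethyl)-2,4-bis(benzyloxy)benzoate | CC(=O)OC(Br)Cc1cc(OCc2ccccc2)cc(OCc2ccccc2)c1C(=O)OCc1ccccc1 | intermediate
14 | benzyl 6-[(2R)-2-acetoxy-13-(benzyloxy)tridecyl]-2,4-bis(benzyloxy)benzoate | CC(=O)O[C@H](CCCCCCCCCCCOCc1ccccc1)Cc1cc(OCc2ccccc2)cc(OCc2ccccc2)c1C(=O)OCc1ccccc1 | intermediate
15 | 2-[(2R)-2-acetoxy-13-hydroxytridecyl]-4,6-dihydroxybenzoic acid | CC(=O)O[C@H](CCCCCCCCCCCO)Cc1cc(O)cc(O)c1C(=O)O | target

## Step count and risk

Total step count: 8. Longest linear sequence: 7 steps (steps 1, 2, 3, 4, 5, 7, 8); step 6 is a one-step side branch.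

**Step 7 (key step).**
- Most likely failure: loss of the electrophile before nickel engages it. The carbonyl oxygen of the ortho benzyl ester can assist ionisation of the C–Br bond of 13 and the benzyl group is then lost, or HBr is eliminated towards the conjugated enol acetate. Enantioselectivity may also erode, because the aryl-bearing flank is bulkier than in usual substrates.
- Fallback, from 3 and 11, returning at 15: the carboxyl carbon is left off until the acetate is in place, and the stereocentre is set by carbonyl addition.
  - Ester 3 is reduced with i-Bu2AlH at −78 °C to 2-[3,5-bis(benzyloxy)phenyl]acetaldehyde F1.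
  - Olefin 11 is hydroborated with Et2BH to [11-(benzyloxy)undecyl]diethylborane F2 and exchanged with Et2Zn to bis[11-(benzyloxy)undecyl]zinc F3.
  - Addition of F3 to F1 with Ti(Oi-Pr)4 and a catalytic amount of the appropriate antipode of trans-1,2-bis(trifluoromethanesulfonamido)cyclohexane should give (2R)-1-[3,5-bis(benzyloxy)phenyl]-13-(benzyloxy)tridecan-2-ol F4, which has no ester to lactonise onto.
  - Ac2O, pyridine and DMAP give (2R)-1-[3,5-bis(benzyloxy)phenyl]-13-(benzyloxy)tridecan-2-yl acetate F5.
  - Vilsmeier–Haack formylation gives (2R)-1-[3,5-bis(benzyloxy)-2-formylphenyl]-13-(benzyloxy)tridecan-2-yl acetate F6.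
  - Pinnick oxidation gives 2-[(2R)-2-acetoxy-13-(benzyloxy)tridecyl]-4,6-bis(benzyloxy)benzoic acid F7, and hydrogenolysis over Pd/C gives 15.

**Step 5.**
- Most likely failure: over-reduction to the primary alcohol followed by lactonisation onto the benzoate, competing attack on the benzyl ester, and enolisation or air oxidation of the arylacetaldehyde during handling.
- Fallback, from 7, returning at 9: chemoselectivity is taken from the reagents and not from temperature control.
  - LiOH (1 equiv) in THF/H2O at 0 °C should saponify only the unhindered methyl ester to 2-{3,5-bis(benzyloxy)-2-[(benzyloxy)carbonyl]phenyl}acetic acid F8.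
  - BH3·SMe2 reduces the acid, and not the ester, to benzyl 2,4-bis(benzyloxy)-6-(2-hydroxyethyl)benzoate F9, which is kept cold.
  - Dess–Martin periodinane with NaHCO3 in CH2Cl2 oxidises F9 at once to 9.

**Step 2.**
- Most likely failure: substitution at the position between the two benzyloxy groups, and loss of benzyl groups under the hot acidic conditions.
- Fallback, from 3, returning at 7 (it replaces steps 2 to 4):
  - NBS in MeCN at 0 °C brominates para to a benzyloxy group under non-acidic conditions to give methyl 2-[3,5-bis(benzyloxy)-2-bromophenyl]acetate F10.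
  - Alkoxycarbonylation with Pd(OAc)2, Xantphos, CO, benzyl alcohol and Et3N in toluene at 80–100 °C gives 7 directly.

**Step 8.**
- Most likely failure: slow cleavage of the primary alkyl benzyl ether compared with the other three benzyl groups. The long exposure this forces gives the free acid time to lose acetic acid by lactonisation or to decarboxylate.
- Fallback, from 10, returning at 15:
  - Alcohol 10 is silylated (t-BuPh2SiCl, imidazole) to tert-butyl(diphenyl)(undec-10-en-1-yloxy)silane F11.
  - F11 is used in place of 11 in the step 7 coupling with 9 and 12, through 13, to give benzyl 6-[(2R)-2-acetoxy-13-(tert-butyldiphenylsilyloxy)tridecyl]-2,4-bis(benzyloxy)benzoate F12.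
  - HF·pyridine in THF gives benzyl 6-[(2R)-2-acetoxy-13-hydroxytridecyl]-2,4-bis(benzyloxy)benzoate F13.
  - A short hydrogenolysis over Pd/C removes the three readily cleaved benzyl groups and gives 15.

## Further compounds

F1 | step 7 | 2-[3,5-bis(benzyloxy)phenyl]acetaldehyde | O=CCc1cc(OCc2ccccc2)cc(OCc2ccccc2)c1
F2 | step 7 | [11-(benzyloxy)undecyl]diethylborane | CCB(CC)CCCCCCCCCCCOCc1ccccc1
F3 | step 7 | bis[11-(benzyloxy)undecyl]zinc | [Zn](CCCCCCCCCCCOCc1ccccc1)CCCCCCCCCCCOCc1ccccc1
F4 | step 7 | (2R)-1-[3,5-bis(benzyloxy)phenyl]-13-(benzyloxy)tridecan-2-ol | O[C@H](CCCCCCCCCCCOCc1ccccc1)Cc1cc(OCc2ccccc2)cc(OCc2ccccc2)c1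
F5 | step 7 | (2R)-1-[3,5-bis(benzyloxy)phenyl]-13-(benzyloxy)tridecan-2-yl acetate | CC(=O)O[C@H](CCCCCCCCCCCOCc1ccccc1)Cc1cc(OCc2ccccc2)cc(OCc2ccccc2)c1
F6 | step 7 | (2R)-1-[3,5-bis(benzyloxy)-2-formylphenyl]-13-(benzyloxy)tridecan-2-yl acetate | CC(=O)O[C@H](CCCCCCCCCCCOCc1ccccc1)Cc1cc(OCc2ccccc2)cc(OCc2ccccc2)c1C=O
F7 | step 7 | 2-[(2R)-2-acetoxy-13-(benzyloxy)tridecyl]-4,6-bis(benzyloxy)benzoic acid | CC(=O)O[C@H](CCCCCCCCCCCOCc1ccccc1)Cc1cc(OCc2ccccc2)cc(OCc2ccccc2)c1C(=O)O
F8 | step 5 | 2-{3,5-bis(benzyloxy)-2-[(benzyloxy)carbonyl]phenyl}acetic acid | OC(=O)Cc1cc(OCc2ccccc2)cc(OCc2ccccc2)c1C(=O)OCc1ccccc1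
F9 | step 5 | benzyl 2,4-bis(benzyloxy)-6-(2-hydroxyethyl)benzoate | OCCc1cc(OCc2ccccc2)cc(OCc2ccccc2)c1C(=O)OCc1ccccc1
F10 | step 2 | methyl 2-[3,5-bis(benzyloxy)-2-bromophenyl]acetate | COC(=O)Cc1cc(OCc2ccccc2)cc(OCc2ccccc2)c1Br
F11 | step 8 | tert-butyl(diphenyl)(undec-10-en-1-yloxy)silane | C=CCCCCCCCCCO[Si](c1ccccc1)(c1ccccc1)C(C)(C)C
F12 | step 8 | benzyl 6-[(2R)-2-acetoxy-13-(tert-butyldiphenylsilyloxy)tridecyl]-2,4-bis(benzyloxy)benzoate | CC(=O)O[C@H](CCCCCCCCCCCO[Si](c1ccccc1)(c1ccccc1)C(C)(C)C)Cc1cc(OCc2ccccc2)cc(OCc2ccccc2)c1C(=O)OCc1ccccc1
F13 | step 8 | benzyl 6-[(2R)-2-acetoxy-13-hydroxytridecyl]-2,4-bis(benzyloxy)benzoate | CC(=O)O[C@H](CCCCCCCCCCCO)Cc1cc(OCc2ccccc2)cc(OCc2ccccc2)c1C(=O)OCc1ccccc1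
A1 | alternative 1 | benzyl 6-[(2R)-13-(benzyloxy)-2-(tert-butyldimethylsilyloxy)tridecyl]-2,4-dihydroxybenzoate | CC(C)(C)[Si](C)(C)O[C@H](CCCCCCCCCCCOCc1ccccc1)Cc1cc(O)cc(O)c1C(=O)OCc1ccccc1
A2 | alternative 1 | 6-[(6R)-17-(benzyloxy)-6-(tert-butyldimethylsilyloxy)-2,4-dioxoheptadecyl]-2,2-dimethyl-4H-1,3-dioxin-4-one | CC(C)(C)[Si](C)(C)O[C@H](CCCCCCCCCCCOCc1ccccc1)CC(=O)CC(=O)CC1=CC(=O)OC(C)(C)O1
A3 | alternative 1 | benzyl (9R)-20-(benzyloxy)-9-(tert-butyldimethylsilyloxy)-3,5,7-trioxoicosanoate | CC(C)(C)[Si](C)(C)O[C@H](CCCCCCCCCCCOCc1ccccc1)CC(=O)CC(=O)CC(=O)CC(=O)OCc1ccccc1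
A4 | alternative 2 | 2,4-bis(benzyloxy)-6-[13-(benzyloxy)-2-methylidenetridecyl]benzoic acid | OC(=O)c1c(OCc2ccccc2)cc(OCc2ccccc2)cc1CC(=C)CCCCCCCCCCCOCc1ccccc1
A5 | alternative 2 | 1,3-bis(benzyloxy)-5-fluorobenzene | Fc1cc(OCc2ccccc2)cc(OCc2ccccc2)c1
A6 | alternative 2 | 3,5-bis(benzyloxy)benzyne | C1#CC(OCc2ccccc2)=CC(OCc2ccccc2)=C1
A7 | alternative 2 | {2-[11-(benzyloxy)undecyl]prop-2-en-1-yl}magnesium chloride | C=C(C[Mg]Cl)CCCCCCCCCCCOCc1ccccc1
A8 | alternative 3 | benzyl 6-[(2R)-2-acetoxy-13-(benzyloxy)tridecyl]-2,4-dihydroxybenzoate | CC(=O)O[C@H](CCCCCCCCCCCOCc1ccccc1)Cc1cc(O)cc(O)c1C(=O)OCc1ccccc1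
A9 | alternative 3 | [(2,2-dimethyl-4-methylidene-4H-1,3-dioxin-6-yl)oxy]trimethylsilane | C=C1C=C(O[Si](C)(C)C)OC(C)(C)O1
A10 | alternative 3 | benzyl (5R)-5-acetoxy-16-(benzyloxy)hexadec-2-ynoate | CC(=O)O[C@H](CCCCCCCCCCCOCc1ccccc1)CC#CC(=O)OCc1ccccc1
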